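**Retrosynthetic overview**

1. Target: normal-series labdane, (13E)-15-acetoxylabda-8,13-dien-19-oic acid (4S,5R,10S). Late cuts: the C15 acetate, the C19 ester protection, the C9–C11 bond (B-alkyl Suzuki coupling of a C8=C9 enol triflate with a C11–C16 borane) and the C8–C17 methyl (enolate methylation of a C9 ketone).
2. Structural feature used: C5–H lies between the two quaternary carbons C4 (CH3, CO2H) and C10 (CH3). A trisubstituted dienophile C4=C5 adding to a diene C3=C2–C1=C10 that ends at the methyl-bearing C10 creates C4, C5 and C10 in one event, and the olefin geometry fixes the two C4 substituents.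
3. Key cut: C5–C10 and C3–C4 by an intramolecular Diels–Alder reaction of an (E,E)-trienal. Ring A (C1–C5, C10) is the cycloadduct ring and ring B (C5–C10) closes in the same step from the C6–C9 tether. The formyl group becomes C18 (CH3), the benzyloxymethyl group becomes C19 (CO2H), and a C9 benzyloxy stereocentre (later the C9 ketone) steers the face.
4. The trienal comes from four pieces: acrolein (C1–C3), a propanoate ylide (C9, C10, C20), 4-chlorobutan-1-ol (C5–C8) and ethyl 2-(diethoxyphosphoryl)acrylate (C4, C18, C19). C9 is set by CBS reduction of a dienone.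
5. Ring order: rings A and B together (step 12). The side chain (C11–C16, from (E)-3-methylpent-2-en-4-yn-1-ol) is attached last.

Key step: step 12

Remark: atom numbers are those of the labdane skeleton; α is the face opposite to the C10 methyl group (C20), β the same face. Step 17 may give either C8 epimer, which is without consequence because C8 becomes sp2 in step 18.

**Route**

Step 1
Reactants: 1 acrolein; 2 ethyl 2-(triphenylphosphoranylidene)propanoate
Product: 3 ethyl (2E)-2-methylpenta-2,4-dienoate
Conditions: CH2Cl2, 0 °C → rt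
Reagents that add atoms: none
Why: Wittig olefination with an ester-stabilised ylide, which reacts only at the aldehyde of acrolein and under thermodynamic control gives the (E)-trisubstituted enoate.

Step 2
Reactants: 3 ethyl (2E)-2-methylpenta-2,4-dienoate
Product: 4 (2E)-N-methoxy-N,2-dimethylpenta-2,4-dienamide
Conditions: MeNHOMe·HCl, i-PrMgCl, THF, −20 → 0 °C
Reagents that add atoms: N,O-dimethylhydroxylamine hydrochloride, CNOC.Cl
Why: Weinreb amide formation by aminolysis of the ester with the chloromagnesium amide, which attacks the ester carbonyl faster than it adds in conjugate fashion to the α-branched dienoate.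

Step 3
Reactants: 5 4-chlorobutan-1-ol
Product: 6 tert-butyl(4-chlorobutoxy)dimethylsilane
Conditions: t-BuMe2SiCl, imidazole, CH2Cl2, 0 °C → rt
Reagents that add atoms: tert-butyldimethylsilyl chloride, CC(C)(C)[Si](C)(C)Cl
Why: Standard silylation of the primary alcohol, which leaves the alkyl chloride free for Grignard formation.

Step 4
Reactants: 6 tert-butyl(4-chlorobutoxy)dimethylsilane; 4 (2E)-N-methoxy-N,2-dimethylpenta-2,4-dienamide
Product: 8 (6E)-1-(tert-butyldimethylsilyloxy)-6-methylnona-6,8-dien-5-one, via Grignard reagent 7 (not isolated)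
Conditions: Mg, I2 (cat.), THF, reflux; then 4, THF, 0 °C; aq. NH4Cl
Reagents that add atoms: none
Why: Grignard formation from the primary chloride followed by acylation with the Weinreb amide, whose chelated tetrahedral magnesium adduct persists until work-up and so stops the addition at the ketone.

Step 5
Reactants: 8 (6E)-1-(tert-butyldimethylsilyloxy)-6-methylnona-6,8-dien-5-one
Product: 9 (5S,6E)-1-(tert-butyldimethylsilyloxy)-6-methylnona-6,8-dien-5-ol
Conditions: (R)-2-methyl-CBS-oxazaborolidine [(3aR)-1-methyl-3,3-diphenyltetrahydro-1H,3H-pyrrolo[1,2-c][1,3,2]oxazaborole] (0.2 equiv), catecholborane, toluene, −78 °C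
Reagents that add atoms: none
Why: Corey–Bakshi–Shibata reduction in which the α-branched dienyl group is the large and the primary alkyl chain the small ketone substituent, so the (R)-catalyst should deliver hydride to the face that gives the (S)-carbinol (C9), while catecholborane at −78 °C does not hydroborate the diene.

Step 6
Reactants: 9 (5S,6E)-1-(tert-butyldimethylsilyloxy)-6-methylnona-6,8-dien-5-ol
Product: 11 tert-butyl{[(5S,6E)-5-(benzyloxy)-6-methylnona-6,8-dien-1-yl]oxy}dimethylsilane, via sodium alkoxide 10 (not isolated)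
Conditions: NaH, THF, 0 °C; BnBr, Bu4NI (cat.), 0 °C → rt
Reagents that add atoms: benzyl bromide, BrCc1ccccc1
Why: Williamson etherification of the sodium alkoxide, which does not touch the C9 stereocentre.

Step 7
Reactants: 11 tert-butyl{[(5S,6E)-5-(benzyloxy)-6-methylnona-6,8-dien-1-yl]oxy}dimethylsilane
Product: 12 (5S,6E)-5-(benzyloxy)-6-methylnona-6,8-dien-1-ol
Conditions: Bu4NF, THF, 0 °C → rt
Reagents that add atoms: none
Why: Fluoride-induced cleavage of the primary silyl ether, to which the benzyl ether and the diene are inert.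

Step 8
Reactants: 12 (5S,6E)-5-(benzyloxy)-6-methylnona-6,8-dien-1-ol
Product: 13 (5S,6E)-5-(benzyloxy)-6-methylnona-6,8-dienal
Conditions: Dess–Martin periodinane (1,1,1-triacetoxy-1,1-dihydro-1,2-benziodoxol-3(1H)-one), CH2Cl2, 0 °C → rt
Reagents that add atoms: none
Why: Dess–Martin oxidation of the primary alcohol to the aldehyde under near-neutral conditions that spare the diene and the dienylic ether.

Step 9
Reactants: 14 ethyl 2-(diethoxyphosphoryl)prop-2-enoate; 13 (5S,6E)-5-(benzyloxy)-6-methylnona-6,8-dienal
Product: 16 ethyl (2E,7S,8E)-7-(benzyloxy)-2-[(benzyloxy)methyl]-8-methylundeca-2,8,10-trienoate, via phosphonate carbanion 15 (not isolated)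
Conditions: BnOH (1.0 equiv), NaH (1.0 equiv), THF, 0 °C; 14, −20 °C; then 13, −20 °C → rt
Reagents that add atoms: benzyl alcohol, OCc1ccccc1
Why: Tandem oxa-Michael addition/Horner–Wadsworth–Emmons olefination, in which benzyl oxide adds to the phosphonoacrylate and the resulting carbanion condenses with the aldehyde to the trisubstituted enoate, expected mainly with the ester trans to the chain (E) as is usual for α-substituted phosphonoacetates and unbranched aldehydes, the minor geometric isomer being removed by chromatography.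

Step 10
Reactants: 16 ethyl (2E,7S,8E)-7-(benzyloxy)-2-[(benzyloxy)methyl]-8-methylundeca-2,8,10-trienoate
Product: 17 (2Z,7S,8E)-7-(benzyloxy)-2-[(benzyloxy)methyl]-8-methylundeca-2,8,10-trien-1-ol (CH2OH trans to the chain; only the CIP descriptor changes)
Conditions: i-Bu2AlH (2.5 equiv), CH2Cl2, −78 °C; aq. Rochelle salt
Reagents that add atoms: none
Why: 1,2-Reduction of the conjugated ester to the allylic alcohol by i-Bu2AlH without change of olefin geometry.

Step 11
Reactants: 17 (2Z,7S,8E)-7-(benzyloxy)-2-[(benzyloxy)methyl]-8-methylundeca-2,8,10-trien-1-ol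
Product: 18 (2E,7S,8E)-7-(benzyloxy)-2-[(benzyloxy)methyl]-8-methylundeca-2,8,10-trienal
Conditions: MnO2, CH2Cl2, rt
Reagents that add atoms: none
Why: Chemoselective MnO2 oxidation of the allylic alcohol to the enal, whose E form (formyl trans to the chain) is also the thermodynamically preferred isomer.

Step 12
Reactants: 18 (2E,7S,8E)-7-(benzyloxy)-2-[(benzyloxy)methyl]-8-methylundeca-2,8,10-trienal
Product: 19 (1R,4aS,5S,8aR)-5-(benzyloxy)-1-[(benzyloxy)methyl]-4a-methyl-1,2,4a,5,6,7,8,8a-octahydronaphthalene-1-carbaldehyde (labdane numbering: 4α-CHO, 4β-CH2OBn, 5α-H, 9β-OBn, 10β-CH3, C1=C2)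
Conditions: MeAlCl2 (1.1 equiv), CH2Cl2, −78 → −20 °C; aq. NaHCO3
Reagents that add atoms: none
Why: MeAlCl2 binds the formyl oxygen and lowers the LUMO of the C4=C5 enal, which adds to the C3=C2–C1=C10 diene in a concerted, asynchronous [4+2] cycloaddition that forms C5–C10 and C3–C4; the closest known reaction type is the alkylaluminium-chloride-promoted intramolecular Diels–Alder reaction of 2-substituted deca-1,7,9-triene-type enals (2,8,10-undecatrienals) to trans-fused octalins with a quaternary carbon from the dienophile. Ring A (C1–C5, C10) closes as the six-membered cycloadduct ring and ring B (C5–C10) closes at the same time through the four-carbon tether C6–C9, which folds as a chair. At C4 the suprafacial addition transfers the E geometry of the dienophile, so that CH2OBn (cis to C6) ends β and CHO (cis to H5) ends α; the C5/C10 relation (trans ring fusion, 10-CH3 anti to H5) follows from the E geometry of the C1=C10 olefin together with the endo position of the aluminium-bound formyl group, which places the tether exo. The absolute sense of C4, C5 and C10 is relayed from the (S)-C9 centre made in step 5: in the chair tether the benzyloxy group should take the equatorial site, anti to the forming C5–C10 bond, and not the axial site where it would meet H5 and H7, and this opens the diene face that leads to the 10β-methyl series. The step thus needs endo selectivity (secured by the Lewis-acid-bound formyl group on an E dienophile) and π-facial selectivity (secured by the C9 ether), and it must be faster than ionisation of the dienylic C9–O bond, which is why a single equivalent of a mild alkylaluminium chloride is used at low temperature. The methyl group that sits cis on the diene terminus C10 hinders the s-cis diene conformation and is expected to make warming to about −20 °C necessary.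

Step 13
Reactants: 19 Diels–Alder adduct (4α-CHO, 4β-CH2OBn, 9β-OBn)
Product: 21 9β-(benzyloxy)-4β-[(benzyloxy)methyl]-4α,10β-dimethyl-5α-H-Δ1-octalin, via hydrazone 20 (not isolated)
Conditions: N2H4·H2O, diethylene glycol, 130 °C; then KOH, 200 °C (−H2O)
Reagents that add atoms: none
Why: Wolff–Kishner reduction (Huang-Minlon procedure) of the non-enolisable neopentyl aldehyde, whose preformed hydrazone loses N2 under KOH to give the C18 methyl group, while the benzyl ethers and the isolated C1=C2 olefin are stable to base and no stereocentre can epimerise.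

Step 14
Reactants: 21 9β-(benzyloxy)-4β-[(benzyloxy)methyl]-4α,10β-dimethyl-5α-H-Δ1-octalin
Product: 22 4β-(hydroxymethyl)-4α,10β-dimethyl-5α-H-trans-decalin-9β-ol
Conditions: H2 (3 atm), 10% Pd/C, EtOH–EtOAc, rt
Reagents that add atoms: none
Why: Catalytic hydrogenation saturates the disubstituted C1=C2 olefin (no new stereocentre) and hydrogenolyses both benzyl ethers at their unhindered benzylic C–O bonds.

Step 15
Reactants: 22 4β-(hydroxymethyl)-4α,10β-dimethyl-5α-H-trans-decalin-9β-ol
Product: 23 4α,10β-dimethyl-9-oxo-5α-H-trans-decalin-4β-carboxylic acid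
Conditions: CrO3, aq. H2SO4, acetone, 0 °C → rt
Reagents that add atoms: water (second carboxyl oxygen, via the aldehyde hydrate), O
Why: Jones oxidation takes the secondary C9 alcohol to the ketone and the neopentyl C19 alcohol, through the aldehyde hydrate, to the acid, and since C10 is quaternary and C5 is not α to a carbonyl nothing can epimerise.

Step 16
Reactants: 23 4α,10β-dimethyl-9-oxo-5α-H-trans-decalin-4β-carboxylic acid
Product: 24 2-(trimethylsilyl)ethyl 4α,10β-dimethyl-9-oxo-5α-H-trans-decalin-4β-carboxylate
Conditions: Me3SiCH2CH2OH, PPh3, diisopropyl azodicarboxylate, THF, 0 °C → rt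
Reagents that add atoms: 2-(trimethylsilyl)ethanol, C[Si](C)(C)CCO
Why: Mitsunobu esterification, in which the hindered tertiary carboxylate is only the nucleophile towards the activated primary alcohol, gives an ester that fluoride can later remove without attack at the shielded C19 carbonyl.

Step 17
Reactants: 24 2-(trimethylsilyl)ethyl 4α,10β-dimethyl-9-oxo-5α-H-trans-decalin-4β-carboxylate
Product: 26 2-(trimethylsilyl)ethyl 4α,8α,10β-trimethyl-9-oxo-5α-H-trans-decalin-4β-carboxylate, via lithium enolate 25 (not isolated)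
Conditions: LiN(i-Pr)2 (1.1 equiv), THF, −78 °C; MeI, −78 → 0 °C
Reagents that add atoms: iodomethane, CI
Why: Enolate alkylation that can only occur at C8 because C10 is quaternary and the ester has no α-hydrogen, the equatorial 8α-methyl epimer being expected as the main product.

Step 18
Reactants: 26 2-(trimethylsilyl)ethyl 4α,8α,10β-trimethyl-9-oxo-5α-H-trans-decalin-4β-carboxylate
Product: 28 2-(trimethylsilyl)ethyl 4α,8,10β-trimethyl-9-(trifluoromethylsulfonyloxy)-5α-H-Δ8-octalin-4β-carboxylate, via potassium enolate 27 (not isolated)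
Conditions: KN(SiMe3)2, THF, −78 → 0 °C; PhNTf2, 0 °C → rt
Reagents that add atoms: N-phenylbis(trifluoromethanesulfonimide), O=S(=O)(N(c1ccccc1)S(=O)(=O)C(F)(F)F)C(F)(F)F
Why: Enolisation towards C8, the only α-carbon that bears hydrogen, and O-sulfonylation of the potassium enolate give the tetrasubstituted C8=C9 enol triflate regiospecifically.

Step 19
Reactants: 29 (2E)-3-methylpent-2-en-4-yn-1-ol
Product: 30 tert-butyldimethyl{[(2E)-3-methylpent-2-en-4-yn-1-yl]oxy}silane
Conditions: t-BuMe2SiCl, imidazole, CH2Cl2, 0 °C → rt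
Reagents that add atoms: tert-butyldimethylsilyl chloride, CC(C)(C)[Si](C)(C)Cl
Why: Standard silylation of the primary allylic alcohol, giving an ether that tolerates hydroboration and palladium catalysis, unlike an allylic acetate.

Step 20
Reactants: 30 tert-butyldimethyl{[(2E)-3-methylpent-2-en-4-yn-1-yl]oxy}silane
Product: 31 tert-butyldimethyl{[(2E)-3-methylpenta-2,4-dien-1-yl]oxy}silane
Conditions: H2 (1 atm, 1 equiv), Pd/CaCO3 poisoned with Pb(OAc)2 (Lindlar catalyst), quinoline, hexane, rt
Reagents that add atoms: none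
Why: Lindlar semi-hydrogenation of the terminal alkyne to the vinyl group, with quinoline and a metered amount of H2 holding back over-reduction and the trisubstituted (E)-olefin left untouched.

Step 21
Reactants: 31 tert-butyldimethyl{[(2E)-3-methylpenta-2,4-dien-1-yl]oxy}silane; 28 C8=C9 enol triflate
Product: 33 2-(trimethylsilyl)ethyl (13E)-15-(tert-butyldimethylsilyloxy)labda-8,13-dien-19-oate, via B-alkyl-9-BBN 32 (not isolated)
Conditions: 9-borabicyclo[3.3.1]nonane dimer, THF, 0 °C → rt; then 28, Pd(dppf)Cl2 (10 mol %), AsPh3, Cs2CO3, DMF–THF–H2O, rt → 50 °C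
Reagents that add atoms: none
Why: 9-BBN hydroborates the terminal carbon of the monosubstituted vinyl group far faster than the trisubstituted olefin, and the primary alkylborane then undergoes B-alkyl Suzuki–Miyaura coupling with the enol triflate, forming C9–C11 with retention of both olefin geometries.

Step 22
Reactants: 33 2-(trimethylsilyl)ethyl (13E)-15-(tert-butyldimethylsilyloxy)labda-8,13-dien-19-oate
Product: 34 (13E)-15-hydroxylabda-8,13-dien-19-oic acid
Conditions: Bu4NF (4 equiv), THF, rt → 40 °C; then dil. HCl to pH 3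
Reagents that add atoms: none
Why: Fluoride removes the silyl ether and, by attack at silicon with loss of ethene, the 2-(trimethylsilyl)ethyl ester, so the hindered C19 ester is cleaved without nucleophilic attack at its carbonyl.

Step 23
Reactants: 34 (13E)-15-hydroxylabda-8,13-dien-19-oic acid
Product: 35 (13E)-15-acetoxylabda-8,13-dien-19-oic acid
Conditions: Ac2O, pyridine, DMAP (cat.), CH2Cl2, 0 °C → rt; aq. NaHCO3, then dil. acid
Reagents that add atoms: acetic anhydride, CC(=O)OC(C)=O
Why: Acylation of the primary allylic alcohol, while the hindered tertiary acid at most forms a mixed anhydride that is hydrolysed again on aqueous work-up.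

**Compound list**

1 | acrolein (prop-2-enal) | C=CC=O | starting material
2 | ethyl 2-(triphenylphosphoranylidene)propanoate | CCOC(=O)C(C)=P(c1ccccc1)(c1ccccc1)c1ccccc1 | starting material
3 | ethyl (2E)-2-methylpenta-2,4-dienoate | C=C/C=C(\C)C(=O)OCC | intermediate
4 | (2E)-N-methoxy-N,2-dimethylpenta-2,4-dienamide | C=C/C=C(\C)C(=O)N(C)OC | intermediate
5 | 4-chlorobutan-1-ol | OCCCCCl | starting material
6 | tert-butyl(4-chlorobutoxy)dimethylsilane | CC(C)(C)[Si](C)(C)OCCCCCl | intermediate
7 | [4-(tert-butyldimethylsilyloxy)butyl]magnesium chloride | CC(C)(C)[Si](C)(C)OCCCC[Mg]Cl | intermediate (not isolated)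
8 | (6E)-1-(tert-butyldimethylsilyloxy)-6-methylnona-6,8-dien-5-one | C=C/C=C(\C)C(=O)CCCCO[Si](C)(C)C(C)(C)C | intermediate
9 | (5S,6E)-1-(tert-butyldimethylsilyloxy)-6-methylnona-6,8-dien-5-ol | C=C/C=C(\C)[C@@H](O)CCCCO[Si](C)(C)C(C)(C)C | intermediate
10 | sodium (5S,6E)-1-(tert-butyldimethylsilyloxy)-6-methylnona-6,8-dien-5-olate | C=C/C=C(\C)[C@@H]([O-])CCCCO[Si](C)(C)C(C)(C)C.[Na+] | intermediate (not isolated)
11 | tert-butyl{[(5S,6E)-5-(benzyloxy)-6-methylnona-6,8-dien-1-yl]oxy}dimethylsilane | C=C/C=C(\C)[C@@H](OCc1ccccc1)CCCCO[Si](C)(C)C(C)(C)C | intermediate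
12 | (5S,6E)-5-(benzyloxy)-6-methylnona-6,8-dien-1-ol | C=C/C=C(\C)[C@@H](OCc1ccccc1)CCCCO | intermediate
13 | (5S,6E)-5-(benzyloxy)-6-methylnona-6,8-dienal | C=C/C=C(\C)[C@@H](OCc1ccccc1)CCCC=O | intermediate
14 | ethyl 2-(diethoxyphosphoryl)prop-2-enoate | C=C(C(=O)OCC)P(=O)(OCC)OCC | starting material
15 | sodium salt of the α-carbanion of ethyl 3-(benzyloxy)-2-(diethoxyphosphoryl)propanoate | CCOC(=O)[C-](COCc1ccccc1)P(=O)(OCC)OCC.[Na+] | intermediate (not isolated)
16 | ethyl (2E,7S,8E)-7-(benzyloxy)-2-[(benzyloxy)methyl]-8-methylundeca-2,8,10-trienoate | C=C/C=C(\C)[C@@H](OCc1ccccc1)CCC/C=C(/C(=O)OCC)COCc1ccccc1 | intermediate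
17 | (2Z,7S,8E)-7-(benzyloxy)-2-[(benzyloxy)methyl]-8-methylundeca-2,8,10-trien-1-ol | C=C/C=C(\C)[C@@H](OCc1ccccc1)CCC/C=C(/CO)COCc1ccccc1 | intermediate
18 | (2E,7S,8E)-7-(benzyloxy)-2-[(benzyloxy)methyl]-8-methylundeca-2,8,10-trienal | C=C/C=C(\C)[C@@H](OCc1ccccc1)CCC/C=C(/C=O)COCc1ccccc1 | intermediate (key-step precursor)
19 | (1R,4aS,5S,8aR)-5-(benzyloxy)-1-[(benzyloxy)methyl]-4a-methyl-1,2,4a,5,6,7,8,8a-octahydronaphthalene-1-carbaldehyde | c1ccccc1CO[C@H]2CCC[C@H]3[C@@](C=O)(COCc4ccccc4)CC=C[C@]23C | intermediate (key-step product)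
20 | hydrazone of 19 (C18H=N–NH2) | c1ccccc1CO[C@H]2CCC[C@H]3[C@@](C=NN)(COCc4ccccc4)CC=C[C@]23C | intermediate (not isolated)
21 | 9β-(benzyloxy)-4β-[(benzyloxy)methyl]-4α,10β-dimethyl-5α-H-Δ1-octalin | c1ccccc1CO[C@H]2CCC[C@H]3[C@@](C)(COCc4ccccc4)CC=C[C@]23C | intermediate
22 | 4β-(hydroxymethyl)-4α,10β-dimethyl-5α-H-trans-decalin-9β-ol | O[C@H]1CCC[C@H]2[C@@](C)(CO)CCC[C@]12C | intermediate
23 | 4α,10β-dimethyl-9-oxo-5α-H-trans-decalin-4β-carboxylic acid | O=C1CCC[C@H]2[C@@](C)(C(=O)O)CCC[C@]12C | intermediate
24 | 2-(trimethylsilyl)ethyl 4α,10β-dimethyl-9-oxo-5α-H-trans-decalin-4β-carboxylate | O=C1CCC[C@H]2[C@@](C)(C(=O)OCC[Si](C)(C)C)CCC[C@]12C | intermediate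
25 | lithium C8=C9 enolate of 24 | [Li+].[O-]C1=CCC[C@H]2[C@@](C)(C(=O)OCC[Si](C)(C)C)CCC[C@]12C | intermediate (not isolated)
26 | 2-(trimethylsilyl)ethyl 4α,8α,10β-trimethyl-9-oxo-5α-H-trans-decalin-4β-carboxylate | O=C1[C@H](C)CC[C@H]2[C@@](C)(C(=O)OCC[Si](C)(C)C)CCC[C@]12C | intermediate
27 | potassium C8=C9 enolate of 26 | [K+].[O-]C1=C(C)CC[C@H]2[C@@](C)(C(=O)OCC[Si](C)(C)C)CCC[C@]12C | intermediate (not isolated)
28 | 2-(trimethylsilyl)ethyl 4α,8,10β-trimethyl-9-(trifluoromethylsulfonyloxy)-5α-H-Δ8-octalin-4β-carboxylate | O=S(=O)(OC1=C(C)CC[C@H]2[C@@](C)(C(=O)OCC[Si](C)(C)C)CCC[C@]12C)C(F)(F)F | intermediate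
29 | (2E)-3-methylpent-2-en-4-yn-1-ol | C#C/C(C)=C/CO | starting material
30 | tert-butyldimethyl{[(2E)-3-methylpent-2-en-4-yn-1-yl]oxy}silane | C#C/C(C)=C/CO[Si](C)(C)C(C)(C)C | intermediate
31 | tert-butyldimethyl{[(2E)-3-methylpenta-2,4-dien-1-yl]oxy}silane | C=C/C(C)=C/CO[Si](C)(C)C(C)(C)C | intermediate
32 | 9-[(3E)-5-(tert-butyldimethylsilyloxy)-3-methylpent-3-en-1-yl]-9-borabicyclo[3.3.1]nonane | CC(C)(C)[Si](C)(C)OC/C=C(\C)CCB1C2CCCC1CCC2 | intermediate (not isolated)
33 | 2-(trimethylsilyl)ethyl (13E)-15-(tert-butyldimethylsilyloxy)labda-8,13-dien-19-oate | CC(C)(C)[Si](C)(C)OC/C=C(\C)CCC1=C(C)CC[C@H]2[C@@](C)(C(=O)OCC[Si](C)(C)C)CCC[C@]12C | intermediate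
34 | (13E)-15-hydroxylabda-8,13-dien-19-oic acid | OC/C=C(\C)CCC1=C(C)CC[C@H]2[C@@](C)(C(=O)O)CCC[C@]12C | intermediate
35 | (13E)-15-acetoxylabda-8,13-dien-19-oic acid, (4S,5R,10S) | CC(=O)OC/C=C(\C)CCC1=C(C)CC[C@H]2[C@@](C)(C(=O)O)CCC[C@]12C | target

**Step count**

Total steps: 23. Longest linear sequence: 20 steps (1, 2, 4–18, 21–23); step 3 and steps 19–20 are side branches.

**Steps most likely to fail**

Step 12. The cycloaddition may be too slow, because the methyl group cis on the diene terminus C10 disfavours the s-cis diene. The warming and extra Lewis acid then needed would allow ionisation of the dienylic C9–O bond and oligomerisation to overtake ring closure. Fallback, with a different mode of activation (ionic Diels–Alder reaction of the acetal): setting out from trienal 18, acetalisation with 1,2-bis(trimethylsilyloxy)ethane and catalytic Me3SiOTf in CH2Cl2 at −78 °C gives the 1,3-dioxolane acetal of 18, F1. A catalytic amount of Me3SiOTf or CF3SO3H at −78 → −40 °C opens it to an alkoxy-substituted allyl cation, a much stronger dienophile, which should cyclise with the same endo and facial preferences to the 1,3-dioxolane acetal of the adduct, F2. Mild hydrolysis (pyridinium p-toluenesulfonate, acetone–H2O) returns to aldehyde 19.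

Step 21. Oxidative addition of the zerovalent palladium catalyst and transmetalation at the tetrasubstituted triflate flanked by the quaternary C10 may be slower than protodeboronation or β-hydride loss of the alkylborane and hydrolysis of the triflate by the aqueous base. Fallback, with a different nucleophile made in a different way and coupled base-free (Negishi coupling): setting out from diene 31, the borane 32 is oxidised with NaOH/H2O2 to the homoallylic alcohol (3E)-5-(tert-butyldimethylsilyloxy)-3-methylpent-3-en-1-ol F3. Appel iodination (I2, PPh3, imidazole) gives tert-butyl{[(2E)-5-iodo-3-methylpent-2-en-1-yl]oxy}dimethylsilane F4. Zinc insertion (Zn dust, LiCl, THF) gives [(3E)-5-(tert-butyldimethylsilyloxy)-3-methylpent-3-en-1-yl]zinc iodide F5. F5 is coupled with triflate 28 under anhydrous conditions (Pd(OAc)2, 2-dicyclohexylphosphino-2′,6′-dimethoxybiphenyl, THF–NMP, 50 °C) to return to 33.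

Step 9. The olefination may leak to the geometric isomer with the ester cis to the chain, as the α-substituent is larger than methyl, and the β-alkoxy carbanion may revert by loss of benzyl oxide. Fallback, with a neutral ylide under thermodynamic control in place of the anionic phosphonate: setting out from aldehyde 13, ethyl (triphenylphosphoranylidene)acetate (2 equiv) is C-alkylated with benzyl chloromethyl ether in CH2Cl2 to [1-(benzyloxy)-3-ethoxy-3-oxopropan-2-yl]triphenylphosphonium chloride F6. The second equivalent of ylide deprotonates F6 to ethyl 3-(benzyloxy)-2-(triphenylphosphoranylidene)propanoate F7. Wittig olefination of 13 with F7 (toluene, 80 °C) returns to the (E)-enoate 16.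

**Further compounds**

F1 | step 12 | 1,3-dioxolane acetal of trienal 18 | C=C/C=C(\C)[C@@H](OCc1ccccc1)CCC/C=C(/C2OCCO2)COCc1ccccc1
F2 | step 12 | 1,3-dioxolane acetal of adduct 19 | c1ccccc1CO[C@H]2CCC[C@H]3[C@@](C5OCCO5)(COCc4ccccc4)CC=C[C@]23C
F3 | step 21 | (3E)-5-(tert-butyldimethylsilyloxy)-3-methylpent-3-en-1-ol | CC(C)(C)[Si](C)(C)OC/C=C(\C)CCO
F4 | step 21 | tert-butyl{[(2E)-5-iodo-3-methylpent-2-en-1-yl]oxy}dimethylsilane | CC(C)(C)[Si](C)(C)OC/C=C(\C)CCI
F5 | step 21 | [(3E)-5-(tert-butyldimethylsilyloxy)-3-methylpent-3-en-1-yl]zinc iodide | CC(C)(C)[Si](C)(C)OC/C=C(\C)CC[Zn]I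
F6 | step 9 | [1-(benzyloxy)-3-ethoxy-3-oxopropan-2-yl]triphenylphosphonium chloride | CCOC(=O)C(COCc1ccccc1)[P+](c1ccccc1)(c1ccccc1)c1ccccc1.[Cl-]
F7 | step 9 | ethyl 3-(benzyloxy)-2-(triphenylphosphoranylidene)propanoate | CCOC(=O)C(COCc1ccccc1)=P(c1ccccc1)(c1ccccc1)c1ccccc1
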